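Plan (ent-labdane numbering, C1–C20):
1. Cuts, in retrosynthetic order: acetyl–O6; C13=C16 and C13–C14; O8–C13 of a temporary δ-lactone; O8–C8; C9–C10 together with C4–C5; then C11–C12, C4–C18, C6–C7 and C1–C10 of the open chain.
2. Forward: the chain is joined in the order C1–C10, C6–C7, C4–C18 (oxirane), C11–C12. One Ti(III) radical cascade then closes ring A (C1, C2, C3, C4, C5, C10) first and ring B (C5, C6, C7, C8, C9, C10) last. The lactone is only a helper ring: it delivers O8 and is opened again by the vinyl nucleophile.
3. Enabling feature: C4 is quaternary and carries CH3 beside CH2OH, the footprint of a 2-alkyl-2-methyloxirane opened at its substituted carbon. This radical site is spaced so that C5=C10 and C8=C9 are each reached by 6-endo closure. All free substituents on rings A and B (C18, O6, C11) are equatorial, which is what an all-chair fold delivers.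
4. Stereochemistry: C6 comes from a catalytic enantioselective vinylogous Mukaiyama aldol. C4, C5, C9 and C10 follow from C6 in the cascade, where both C4 epimers of the oxirane converge on one planar radical. C8 comes from the tethered lactonisation.

Key step: step 11

Assumption: the (R,R)-bisphosphoramide of step 5 is taken to expose the Re face of enal 7; if the sense is the opposite, its antipode is used and nothing else changes.

Step 1
Reactants: 1 2-(3-chloropropyl)-2-methyl-1,3-dioxolane; 2 methyl but-2-ynoate
Product: 4 methyl (2E)-3-methyl-6-(2-methyl-1,3-dioxolan-2-yl)hex-2-enoate, via Grignard reagent 3 (not isolated)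
Conditions: Mg, THF, reflux; CuBr·SMe2 (1.05 equiv), THF, −78 °C; 2, −78 °C; sat aq NH4Cl at −78 °C
Reagents that add atoms: none
Why: Syn-carbocupration of the acetylenic ester by the Grignard-derived organocopper reagent, followed by cold protonation, should place the C1 chain trans to the ester and so fix the E geometry of C5=C10 (conjugate addition of an organocopper reagent to an alkynoate).

Step 2
Reactants: 4 methyl (2E)-3-methyl-6-(2-methyl-1,3-dioxolan-2-yl)hex-2-enoate
Product: 6 (6E)-8-hydroxy-6-methyloct-6-en-2-one, via ketal alcohol 5 (not isolated)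
Conditions: DIBAL-H (2.5 equiv), CH2Cl2, −78 °C; then 1 M HCl, THF, 0 °C to rt
Reagents that add atoms: water: O
Why: DIBAL-H reduces the enoate 1,2 without touching the alkene, and the dilute-acid work-up hydrolyses the dioxolane, so the C4 ketone is freed in the same operation (ester reduction followed by acetal hydrolysis).

Step 3
Reactants: 6 (6E)-8-hydroxy-6-methyloct-6-en-2-one
Product: 7 (2E)-3-methyl-7-oxooct-2-enal
Conditions: MnO2 (15 equiv), CH2Cl2, rt
Reagents that add atoms: none
Why: Activated MnO2 oxidises only the allylic alcohol and should leave the alkene geometry and the saturated ketone unchanged (chemoselective allylic oxidation).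

Step 4
Reactants: 8 methyl 3-methylbut-2-enoate
Product: 10 tert-butyl[(1-methoxy-3-methylbuta-1,3-dien-1-yl)oxy]dimethylsilane, via lithium dienolate 9 (not isolated)
Conditions: LDA, THF–DMPU, −78 °C; TBSCl, −78 °C to rt
Reagents that add atoms: tert-butyldimethylsilyl chloride: CC(C)(C)[Si](C)(C)Cl
Why: Kinetic γ-deprotonation of the senecioate gives the extended enolate, which is trapped on oxygen (silyl dienol ether formation).

Step 5
Reactants: 7 (2E)-3-methyl-7-oxooct-2-enal; 10 tert-butyl[(1-methoxy-3-methylbuta-1,3-dien-1-yl)oxy]dimethylsilane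
Product: 11 methyl (2E,5R,6E)-5-hydroxy-3,7-dimethyl-11-oxododeca-2,6-dienoate
Conditions: SiCl4 (1.1 equiv), (R,R)-BINAM-derived bisphosphoramide (5 mol %), i-Pr2NEt (10 mol %), CH2Cl2, −78 °C; sat aq NaHCO3
Reagents that add atoms: none
Why: In this catalytic enantioselective vinylogous Mukaiyama aldol addition the chiral phosphoramide-bound silyl cation activates only the conjugated aldehyde, the dienolate reacts at its γ-carbon (C7) on the Re face to set (6R), and the open transition state should give the E C8=C9 enoate.

Step 6
Reactants: 11 methyl (2E,5R,6E)-5-hydroxy-3,7-dimethyl-11-oxododeca-2,6-dienoate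
Product: 12 methyl (2E,5R,6E)-3,7-dimethyl-11-oxo-5-(triethylsilyloxy)dodeca-2,6-dienoate
Conditions: TESCl, imidazole, CH2Cl2, 0 °C to rt
Reagents that add atoms: chlorotriethylsilane: CC[Si](CC)(CC)Cl
Why: Standard silylation masks O6 against ylide, hydride and enolate with a group that is labile enough to fall off in the acid step 12.

Step 7
Reactants: 12 methyl (2E,5R,6E)-3,7-dimethyl-11-oxo-5-(triethylsilyloxy)dodeca-2,6-dienoate
Product: 13 methyl (2E,5R,6E)-3,7-dimethyl-10-(2-methyloxiran-2-yl)-5-(triethylsilyloxy)deca-2,6-dienoate (both C4 epimers)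
Conditions: Me3SI, n-BuLi, THF, −10 °C (ylide preformed); then 12, −10 to 0 °C
Reagents that add atoms: trimethylsulfonium iodide: C[S+](C)C.[I-]
Why: Corey–Chaykovsky methylene transfer should reach the unhindered methyl ketone faster than the β,β-disubstituted enoate, and no facial control at C4 is expected or needed because step 11 erases this centre.

Step 8
Reactants: 13 methyl (2E,5R,6E)-3,7-dimethyl-10-(2-methyloxiran-2-yl)-5-(triethylsilyloxy)deca-2,6-dienoate
Product: 14 (2E,5R,6E)-3,7-dimethyl-10-(2-methyloxiran-2-yl)-5-(triethylsilyloxy)deca-2,6-dien-1-ol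
Conditions: DIBAL-H (2.2 equiv), CH2Cl2, −78 °C; aq Rochelle salt
Reagents that add atoms: none
Why: At −78 °C DIBAL-H reduces the enoate 1,2 to the allylic alcohol while the 2,2-dialkyloxirane and the silyl ether should survive (ester reduction).

Step 9
Reactants: 14 (2E,5R,6E)-3,7-dimethyl-10-(2-methyloxiran-2-yl)-5-(triethylsilyloxy)deca-2,6-dien-1-ol
Product: 15 2-[(4E,6R,8E)-10-bromo-4,8-dimethyl-6-(triethylsilyloxy)deca-4,8-dien-1-yl]-2-methyloxirane
Conditions: CBr4, PPh3, 2,6-lutidine, CH2Cl2, −30 °C
Reagents that add atoms: carbon tetrabromide: BrC(Br)(Br)Br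
Why: The Appel reaction converts the primary allylic alcohol by SN2 under buffered neutral conditions, so the E alkene and the oxirane should stay intact.

Step 10
Reactants: 15 2-[(4E,6R,8E)-10-bromo-4,8-dimethyl-6-(triethylsilyloxy)deca-4,8-dien-1-yl]-2-methyloxirane; 16 tert-butyl acetate
Product: 18 tert-butyl (4E,7R,8E)-5,9-dimethyl-12-(2-methyloxiran-2-yl)-7-(triethylsilyloxy)dodeca-4,8-dienoate, via lithium enolate 17 (not isolated)
Conditions: 16, LDA, THF, −78 °C; then 15, DMPU, −78 to −30 °C
Reagents that add atoms: none
Why: SN2 alkylation of the ester enolate by the primary allylic bromide forms C11–C12 with retention of alkene geometry, and an oxirane is inert to a lithium enolate at this temperature (enolate alkylation).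

Step 11
Reactants: 18 tert-butyl (4E,7R,8E)-5,9-dimethyl-12-(2-methyloxiran-2-yl)-7-(triethylsilyloxy)dodeca-4,8-dienoate
Product: 22 tert-butyl ent-18-hydroxy-6α-(triethylsilyloxy)-14,15,16-trinorlabd-8(17)-en-13-oate, via C4 radical 19 (not isolated), via C10 radical 20 (not isolated), via C8 radical 21 (not isolated)
Conditions: Cp2TiCl2 (2.5 equiv), Mn dust (8 equiv), degassed THF, rt, slow addition of 18 at high dilution; sat aq NaH2PO4
Reagents that add atoms: none
Why: Titanocene(III) chloride opens either C4 epimer of the oxirane by single-electron transfer to the same planar tertiary β-titanoxy radical 19, which adds to C5 (ring A, 6-endo-trig) to give the tertiary C10 radical 20, which adds to C9 (ring B, 6-endo-trig, C9–C10 bond) to give the tertiary C8 radical 21, from which a second Ti(III) takes a hydrogen atom of C17 to leave the 8(17)-alkene. The closest known reaction type is the titanocene(III)-mediated radical cascade cyclisation of epoxypolyprenes to trans-decalins that end in an exocyclic methylene group. C5 is controlled by C6, because A(1,3) strain with the cis methyl C20 holds H6 in the alkene plane and the bulky radical should then approach anti to the C7 chain, which leaves O6 equatorial, and C4 is controlled by the chair transition state, in which the large CH2OTiCp2Cl arm takes the equatorial site away from C20. C10 is controlled by the chair-like closure of ring B (trans ring fusion, axial C20) and C9 by the E geometry of C8=C9, which puts C11 equatorial. The step needs endo over exo regioselectivity, secured by the methyl groups on C10 and C8 that crowd the exo positions and make each new radical tertiary, and chemoselectivity, secured because the silyl ether and the tert-butyl ester are inert to Ti(III) and the side chain offers radical 21 no π bond. It is stereoconvergent at C4, and any Δ7 alkene from the termination is harmless because step 12 passes through the same C8 cation.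

Step 12
Reactants: 22 tert-butyl ent-18-hydroxy-6α-(triethylsilyloxy)-14,15,16-trinorlabd-8(17)-en-13-oate
Product: 23 ent-6α,18-dihydroxy-14,15,16-trinorlabdan-13,8α-olide
Conditions: TFA–CH2Cl2 1:4, 0 °C, short contact; then sat aq NaHCO3–MeOH, rt
Reagents that add atoms: none
Why: In this Brønsted-acid lactonisation TFA removes the tert-butyl and TES groups and protonates C17, and the C13 carboxyl on the equatorial C9 chain should capture the tertiary C8 cation from the face opposite C20 through a chair-like six-membered closure, which makes O8 equatorial and C17 axial (kinetic trans-fused δ-lactone).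

Step 13
Reactants: 23 ent-6α,18-dihydroxy-14,15,16-trinorlabdan-13,8α-olide
Product: 24 ent-6α,8α,18-trihydroxy-16-norlabd-14-en-13-one
Conditions: CH2=CHMgBr (3.5 equiv), THF, −78 to −40 °C; sat aq NH4Cl at −40 °C
Reagents that add atoms: vinylmagnesium bromide: C=C[Mg]Br
Why: In this mono-addition of a Grignard reagent to a lactone two equivalents are consumed by O6–H and O18–H, and the magnesium hemiketal of the hindered tertiary-alkoxy lactone should persist in the cold, so the enone appears only on quenching.

Step 14
Reactants: 24 ent-6α,8α,18-trihydroxy-16-norlabd-14-en-13-one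
Product: 25 ent-6α,8α,18-trihydroxylabda-13(16),14-diene (andalusol)
Conditions: Ph3PCH3Br (6 equiv), n-BuLi (5.5 equiv), THF, 0 °C; then 24, 0 °C to rt
Reagents that add atoms: methyltriphenylphosphonium bromide: C[P+](c1ccccc1)(c1ccccc1)c1ccccc1.[Br-]
Why: Wittig methylenation attacks the enone carbonyl 1,2 to give the 2-substituted 1,3-diene, the open hydroxy ketone is fed from its hemiketal, and no stereocentre is touched.

Step 15
Reactants: 25 ent-6α,8α,18-trihydroxylabda-13(16),14-diene
Product: 27 ent-6α-acetoxy-8α,18-dihydroxylabda-13(16),14-diene, via cyclic orthoacetate 26 (not isolated)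
Conditions: MeC(OMe)3 (3 equiv), PPTS (5 mol %), CH2Cl2, rt; then AcOH–H2O 4:1, 0 °C; neutral work-up
Reagents that add atoms: trimethyl orthoacetate: CC(OC)(OC)OC; water: O
Why: O6 and O18 are the only hydroxyl pair that can bridge, so orthoester exchange should give the six-membered orthoacetate 26, whose mild hydrolysis should release the less hindered primary O18 and leave the acetyl group on O6, while the tertiary O8–H stays free (regioselective monoacylation of a diol through its cyclic orthoester).

Compound list
1 | 2-(3-chloropropyl)-2-methyl-1,3-dioxolane | CC1(CCCCl)OCCO1 | starting material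
2 | methyl but-2-ynoate | CC#CC(=O)OC | starting material
3 | [3-(2-methyl-1,3-dioxolan-2-yl)propyl]magnesium chloride | CC1(CCC[Mg]Cl)OCCO1 | intermediate
4 | methyl (2E)-3-methyl-6-(2-methyl-1,3-dioxolan-2-yl)hex-2-enoate | COC(=O)/C=C(\C)CCCC1(C)OCCO1 | intermediate
5 | (2E)-3-methyl-6-(2-methyl-1,3-dioxolan-2-yl)hex-2-en-1-ol | OC/C=C(\C)CCCC1(C)OCCO1 | intermediate
6 | (6E)-8-hydroxy-6-methyloct-6-en-2-one | CC(=O)CCC/C(C)=C/CO | intermediate
7 | (2E)-3-methyl-7-oxooct-2-enal | CC(=O)CCC/C(C)=C/C=O | intermediate
8 | methyl 3-methylbut-2-enoate | CC(C)=CC(=O)OC | starting material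
9 | lithium 1-methoxy-3-methylbuta-1,3-dien-1-olate | C=C(C)C=C(OC)O[Li] | intermediate
10 | tert-butyl[(1-methoxy-3-methylbuta-1,3-dien-1-yl)oxy]dimethylsilane (ketene acetal geometry not defined) | C=C(C)C=C(OC)O[Si](C)(C)C(C)(C)C | intermediate
11 | methyl (2E,5R,6E)-5-hydroxy-3,7-dimethyl-11-oxododeca-2,6-dienoate | CC(=O)CCC/C(C)=C/[C@H](O)C/C(C)=C/C(=O)OC | intermediate
12 | methyl (2E,5R,6E)-3,7-dimethyl-11-oxo-5-(triethylsilyloxy)dodeca-2,6-dienoate | CC(=O)CCC/C(C)=C/[C@H](O[Si](CC)(CC)CC)C/C(C)=C/C(=O)OC | intermediate
13 | methyl (2E,5R,6E)-3,7-dimethyl-10-(2-methyloxiran-2-yl)-5-(triethylsilyloxy)deca-2,6-dienoate, both C4 epimers | CC1(CCC/C(C)=C/[C@H](O[Si](CC)(CC)CC)C/C(C)=C/C(=O)OC)CO1 | intermediate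
14 | (2E,5R,6E)-3,7-dimethyl-10-(2-methyloxiran-2-yl)-5-(triethylsilyloxy)deca-2,6-dien-1-ol, both C4 epimers | CC1(CCC/C(C)=C/[C@H](O[Si](CC)(CC)CC)C/C(C)=C/CO)CO1 | intermediate
15 | 2-[(4E,6R,8E)-10-bromo-4,8-dimethyl-6-(triethylsilyloxy)deca-4,8-dien-1-yl]-2-methyloxirane, both C4 epimers | CC1(CCC/C(C)=C/[C@H](O[Si](CC)(CC)CC)C/C(C)=C/CBr)CO1 | intermediate
16 | tert-butyl acetate | CC(=O)OC(C)(C)C | starting material
17 | lithium enolate of tert-butyl acetate | C=C(O[Li])OC(C)(C)C | intermediate
18 | tert-butyl (4E,7R,8E)-5,9-dimethyl-12-(2-methyloxiran-2-yl)-7-(triethylsilyloxy)dodeca-4,8-dienoate, both C4 epimers | CC1(CCC/C(C)=C/[C@H](O[Si](CC)(CC)CC)C/C(C)=C/CCC(=O)OC(C)(C)C)CO1 | intermediate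
19 | acyclic tertiary C4 radical with O18 bound to Cp2Ti(IV)Cl | C[C](CO[Ti](Cl)(C1C=CC=C1)C1C=CC=C1)CCC/C(C)=C/[C@H](O[Si](CC)(CC)CC)C/C(C)=C/CCC(=O)OC(C)(C)C | intermediate
20 | monocyclic tertiary C10 radical (ring A closed; C18 and C6 equatorial) | CC(C)(C)OC(=O)CC/C=C(\C)C[C@@H](O[Si](CC)(CC)CC)[C@H]1[C](C)CCC[C@]1(C)CO[Ti](Cl)(C2C=CC=C2)C2C=CC=C2 | intermediate
21 | bicyclic tertiary C8 radical (trans-decalin) | CC(C)(C)OC(=O)CC[C@H]1[C@]2(C)CCC[C@](C)(CO[Ti](Cl)(C3C=CC=C3)C3C=CC=C3)[C@H]2[C@H](O[Si](CC)(CC)CC)C[C]1C | intermediate
22 | tert-butyl ent-18-hydroxy-6α-(triethylsilyloxy)-14,15,16-trinorlabd-8(17)-en-13-oate (trans-decalin; C18, O6 and C11 equatorial; C19 and C20 axial) | CC(C)(C)OC(=O)CC[C@H]1[C@]2(C)CCC[C@](C)(CO)[C@H]2[C@H](O[Si](CC)(CC)CC)CC1=C | intermediate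
23 | ent-6α,18-dihydroxy-14,15,16-trinorlabdan-13,8α-olide (trans-fused δ-lactone; O8 equatorial, C17 axial) | O=C1CC[C@H]2[C@]3(C)CCC[C@](C)(CO)[C@H]3[C@H](O)C[C@]2(C)O1 | intermediate
24 | ent-6α,8α,18-trihydroxy-16-norlabd-14-en-13-one | C=CC(=O)CC[C@H]1[C@]2(C)CCC[C@](C)(CO)[C@H]2[C@H](O)C[C@]1(C)O | intermediate
25 | ent-6α,8α,18-trihydroxylabda-13(16),14-diene (andalusol) | C=CC(=C)CC[C@H]1[C@]2(C)CCC[C@](C)(CO)[C@H]2[C@H](O)C[C@]1(C)O | intermediate
26 | 6,18-O-(1-methoxyethylidene) derivative of 25 (orthoester carbon not defined) | C=CC(=C)CC[C@H]1[C@]2(C)CCC[C@](C)(CO3)[C@H]2[C@H](OC3(C)OC)C[C@]1(C)O | intermediate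
27 | ent-6α-acetoxy-8α,18-dihydroxylabda-13(16),14-diene, (4S,5S,6R,8S,9S,10R) | C=CC(=C)CC[C@H]1[C@]2(C)CCC[C@](C)(CO)[C@H]2[C@H](OC(C)=O)C[C@]1(C)O | target

Total step count: 15. Longest linear sequence: 14 (steps 1–3 and 5–15; step 4 is a one-step branch).

Steps most likely to fail

Step 11. The C10 radical may lose a hydrogen atom to Ti(III) before ring B closes. The approach of the C4 radical to C5 may be insufficiently face-selective. The CH2OTi arm may be pushed into the axial site by the neighbouring O6 group. Fallback: setting out from 18, the Ti(III) opening is used only for ring A, which gives the monocyclic 9,10-seco alcohol with a C10(20) methylene group F1. Ring B is then closed by a cationic event instead of a radical one. Chlorosulfonic acid in 2-nitropropane at −78 °C (or SnCl4 in CH2Cl2) protonates C20. The C10 cation is attacked by C9 of the E alkene through a chair, and the carboxyl group traps C8. This is the known acid cyclisation of monocyclic homofarnesic-type acids to trans-fused lactones. The tert-butyl and TES groups are lost in the same operation, and the route is rejoined at 23.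

Step 12. The C8 cation may deprotonate reversibly to the tetrasubstituted Δ8 alkene, with loss of the C9 configuration. The lactone may re-ionise and drift to the 8-epimer. Ring B may open by a retro-Prins path once O6 is unmasked. Fallback: setting out from 22, the C8–O8 bond is made by radical hydrofunctionalisation instead of protonation. A cobalt(salen) catalyst with N-fluoro-2,4,6-trimethylpyridinium triflate and 1,1,3,3-tetramethyldisiloxane in PhCF3 at rt transfers a hydrogen atom to C17. The ester carbonyl displaces the oxidised alkylcobalt species at C8, which gives the TES-protected δ-lactone F2 under non-acidic, irreversible conditions. HF·pyridine in THF then removes the silyl group, and the route is rejoined at 23.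

Step 15. The hemiorthoester may collapse without selectivity, and the acetyl group may migrate from O6 to O18 during work-up. Fallback: setting out from 25, both accessible hydroxyl groups are acetylated (Ac2O, pyridine, catalytic DMAP, rt; the tertiary O8–H stays free) to give the 6,18-diacetate F3. Immobilised Candida antarctica lipase B with n-butanol in MTBE at 35 °C then removes only the exposed primary acetate by transesterification. The medium is neutral and does not trigger acyl migration, and the route is rejoined at 27.

Further compounds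
F1 | step 11 | tert-butyl ent-18-hydroxy-6α-(triethylsilyloxy)-14,15,16-trinor-9,10-secolabda-8(9)E,10(20)-dien-13-oate | CC(C)(C)OC(=O)CC/C=C(\C)C[C@@H](O[Si](CC)(CC)CC)[C@H]1C(=C)CCC[C@]1(C)CO
F2 | step 12 | ent-18-hydroxy-6α-(triethylsilyloxy)-14,15,16-trinorlabdan-13,8α-olide | O=C1CC[C@H]2[C@]3(C)CCC[C@](C)(CO)[C@H]3[C@H](O[Si](CC)(CC)CC)C[C@]2(C)O1
F3 | step 15 | ent-6α,18-diacetoxy-8α-hydroxylabda-13(16),14-diene | C=CC(=C)CC[C@H]1[C@]2(C)CCC[C@](C)(COC(C)=O)[C@H]2[C@H](OC(C)=O)C[C@]1(C)O
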